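Wednesday's flask came first, and Friday's repeats it with more free catalyst, 0.14 mol% against 0.096 mol%, while the impurity stays at 25 µM.

- Friday's: starting material 0.050 M; reagent 0.950 equiv; free catalyst 0.14 mol%; impurity 25 µM; time 6.0 min
- Wednesday's: starting material 0.050 M; reagent 0.950 equiv; free catalyst 0.096 mol%; impurity 25 µM; time 6.0 min

- which of these there is most of at the end, counted by the starting material in it, Friday's (side product / catalyst intermediate A / target / starting material)
- which of these there is most of at the end, counted by the starting material in it, Wednesday's (side product / catalyst intermediate A / target / starting material)
- how much there is at the end of the one of these that leads, in percent of the starting material charged: Friday's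
- how much there is at the end of the one of these that leads, in percent of the starting material charged: Wednesday's

    free catalyst + impurity → spent catalyst (k1 = 4.7 × 10⁵ M⁻¹ min⁻¹)
    catalyst intermediate C → free catalyst + target (k2 = 490 min⁻¹)
    starting material + by-product → side product (k3 = 0.30 M⁻¹ min⁻¹)
    reagent + catalyst intermediate A → catalyst intermediate B (k4 = 3400 M⁻¹ min⁻¹)
    catalyst intermediate B ⇌ by-product + catalyst intermediate C (K5 = 0.019 M, k5 = 38000 min⁻¹)
    starting material + free catalyst → catalyst intermediate A (k6 = 1.7 × 10⁵ M⁻¹ min⁻¹)

You can follow free catalyst in each flask. Starting material takes it into catalyst intermediate A, which takes up reagent, passes through catalyst intermediates B and C, and gives back free catalyst with target. Impurity turns it into spent catalyst instead. Both captures are proportional to free catalyst, so when you divide one rate by the other, free catalyst and time both drop out.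

The poison ratio, 2.76, is the constant of capture by impurity, 4.7 × 10⁵ M⁻¹ min⁻¹, over that of capture by starting material, 1.7 × 10⁵ M⁻¹ min⁻¹: a selectivity factor. With side product set aside, the fraction of impurity left is the fraction of starting material left raised to this ratio.

Set up a small table by the fraction of starting material left. At 0.7, impurity stands at 37.4% and 15.7 µM of catalyst is spent. At 0.5, it stands at 14.8% and 21.3 µM is spent.

Now subtract these from the charges, 70.0 µM for Friday's and 48.0 µM for Wednesday's. Friday's keeps 54.3 µM working in the first row and 48.7 µM in the second; Wednesday's keeps 32.3 µM and 26.7 µM. Reading the second row, the same loss costs Wednesday's 44.4% of its catalyst, more than Friday's 30.4%.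

One turn takes about 0.0109 min, with reagent taken at 0.7 of its charge, and capture by reagent takes longer than release of target. I set aside the return of by-product and catalyst intermediate C to catalyst intermediate B. Taking Friday's from the second row and Wednesday's from the first, I expect target to lead Friday's at 53.7%, and starting material to lead Wednesday's at 64.4%.

The forecast, whose figures differ from mine, gives target at 52% for Friday's and starting material at 60% for Wednesday's, holding that “the impurity is consumed only through free catalyst”.

The simulation gives target at 52.2% in Friday's and starting material at 60.0% in Wednesday's.

Put the starting material actually left into the poison ratio, and Friday's has lost 31.5% of its catalyst and Wednesday's 39.4%; the flasks hold 31.2% and 38.7% as spent catalyst. Friday's leaves 46.0% of starting material; with the difference in loading of free catalyst taken away, so that the flask runs at Wednesday's 0.096 mol%, it leaves 60.0%, and that difference is the main reason for the gap between the two flasks.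

Now take a neighbour of Friday's with 6.3 × 10⁻⁵ M of impurity. At the 0.7 row, the ratio leaves it 30.5 µM working, against Wednesday's 32.3 µM, so you should expect Wednesday's outcome. It ends with 59.2% of starting material and 39.2% of target.

The constants were drawn at random within sensible limits; the flask was simulated.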